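Ring B is taken apart across C2–C3 and C1–C6: its C1 carbonyl and C2 heptyl group come from a dec-2-ynoate, and C3–C6 with the C4 and C6 oxygens from a 1,1,3-trioxygenated butadiene. The key step exploits this resorcylate pattern of ring B, so the hindered depside ester is already in place as an unhindered aryl alkynoate of the ring A phenol before ring B exists. One thermal Diels–Alder/aromatisation builds ring B with its substituents in the correct positions. The precursor is benzyl 4-(dec-2-ynoyloxy)-2-heptyl-6-methoxybenzoate, made from methyl orsellinate; O-methylation and hydrogenolysis finish the synthesis.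

Key step: step 11

Assumption (chemistry): the ketene acetal double bond of diene 20 is written as E; either geometric isomer, or a mixture, would serve equally, because that carbon becomes the planar aromatic C6 of ring B. LiN(iPr)2 is taken as a commercial solution.

Step 1
Reactants: 1 methyl orsellinate (methyl 2,4-dihydroxy-6-methylbenzoate)
Product: 2 methyl 2-hydroxy-4-(methoxymethoxy)-6-methylbenzoate
Conditions: MOMCl (1.1 equiv), iPr2NEt, CH2Cl2, 0 °C to rt
Reagents that add atoms: chloromethyl methyl ether (MOMCl), COCCl
Why: The 2-hydroxyl is tied up in a hydrogen bond to the ester carbonyl, so O-alkylation (Williamson-type MOM ether formation) should occur only at the free, more acidic 4-hydroxyl.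

Step 2
Reactants: 2 methyl 2-hydroxy-4-(methoxymethoxy)-6-methylbenzoate
Product: 3 methyl 2-methoxy-4-(methoxymethoxy)-6-methylbenzoate
Conditions: MeI, K2CO3, DMF, 40 °C
Reagents that add atoms: iodomethane, CI
Why: Williamson etherification with carbonate in a dipolar solvent should methylate the remaining chelated phenol, while the MOM acetal and the methyl ester are inert to these conditions.

Step 3
Reactants: 3 methyl 2-methoxy-4-(methoxymethoxy)-6-methylbenzoate; 4 1-iodohexane
Product: 6 methyl 2-heptyl-6-methoxy-4-(methoxymethoxy)benzoate, via benzylic lithium species 5 (not isolated)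
Conditions: LiN(iPr)2 (1.2 equiv), THF, −78 °C (3 added slowly to the base); then 4 (1.5 equiv), −78 to 0 °C
Reagents that add atoms: none
Why: Lateral lithiation of the ortho-toluate gives an ester-stabilised benzylic anion whose SN2 alkylation by the primary iodide extends the methyl group to heptyl; the low temperature, the inverse addition and the flanked ester carbonyl suppress Claisen-type self-condensation.

Step 4
Reactants: 6 methyl 2-heptyl-6-methoxy-4-(methoxymethoxy)benzoate
Product: 8 2-heptyl-6-methoxy-4-(methoxymethoxy)benzoic acid, via potassium carboxylate 7 (not isolated)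
Conditions: KOH (excess), DMSO–H2O (4:1), 90 °C; then cold 1 M HCl to pH 3, 0 °C
Reagents that add atoms: potassium hydroxide, [K+].[OH-]
Why: Saponification of the hindered methyl ester is forced by poorly solvated hydroxide in hot aqueous DMSO, conditions to which the aryl methyl ether and the MOM acetal are stable, and brief cold acidification frees the acid without cleaving the acetal.

Step 5
Reactants: 8 2-heptyl-6-methoxy-4-(methoxymethoxy)benzoic acid
Product: 9 benzyl 2-heptyl-6-methoxy-4-(methoxymethoxy)benzoate
Conditions: BnBr (1.2 equiv), K2CO3, DMF, rt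
Reagents that add atoms: benzyl bromide, BrCc1ccccc1
Why: Carboxylate O-alkylation is an SN2 reaction at the benzylic carbon of the bromide, so the steric shielding of the carbonyl carbon does not matter and no other nucleophilic site is present.

Step 6
Reactants: 9 benzyl 2-heptyl-6-methoxy-4-(methoxymethoxy)benzoate
Product: 10 benzyl 2-heptyl-4-hydroxy-6-methoxybenzoate
Conditions: HCl (catalytic, methanolic), MeOH, 40 °C
Reagents that add atoms: none
Why: Acid-catalysed acetal exchange with methanol removes the MOM group as dimethoxymethane, while the hindered benzyl ester and the aryl methyl ether should not react under such mild acid.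

Step 7
Reactants: 11 1-nonyne
Product: 14 dec-2-ynoic acid, via lithium nonynide 12 (not isolated), via lithium dec-2-ynoate 13 (not isolated)
Conditions: n-BuLi (1.05 equiv), THF, −78 °C; CO2 (gas), −78 to 0 °C; then 1 M HCl
Reagents that add atoms: carbon dioxide, O=C=O
Why: Deprotonation of the terminal alkyne and carboxylation of the lithium acetylide with carbon dioxide is the standard entry to alk-2-ynoic acids.

Step 8
Reactants: 10 benzyl 2-heptyl-4-hydroxy-6-methoxybenzoate; 14 dec-2-ynoic acid
Product: 15 benzyl 4-(dec-2-ynoyloxy)-2-heptyl-6-methoxybenzoate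
Conditions: DCC (1.1 equiv), DMAP (0.1 equiv), CH2Cl2, 0 °C to rt
Reagents that add atoms: none
Why: In this Steglich esterification the carbodiimide activates the unhindered ynoic acid and DMAP passes the acyl group to the only free nucleophile, the ring A phenol, at low temperature so that conjugate addition to the triple bond should not compete.

Step 9
Reactants: 16 methyl acetoacetate
Product: 18 methyl (E)-3-methoxybut-2-enoate, via dimethyl ketal 17 (not isolated)
Conditions: HC(OMe)3 (1.2 equiv), H2SO4 (catalytic), MeOH, rt; then heating and distillation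
Reagents that add atoms: trimethyl orthoformate, COC(OC)OC
Why: Acid-catalysed ketalisation of the ketone by the orthoformate followed by thermal loss of methanol gives the conjugated enol ether, of which the E isomer is the thermodynamic product.

Step 10
Reactants: 18 methyl (E)-3-methoxybut-2-enoate
Product: 20 (E)-1,3-dimethoxy-1-(trimethylsilyloxy)buta-1,3-diene, via lithium dienolate 19 (not isolated)
Conditions: LiN(iPr)2 (1.1 equiv), THF, −78 °C; Me3SiCl (1.2 equiv), −78 °C to rt; non-aqueous work-up, distillation under reduced pressure
Reagents that add atoms: chlorotrimethylsilane, C[Si](C)(C)Cl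
Why: Kinetic gamma-deprotonation of the beta-methoxy enoate gives the extended dienolate, which the hard silyl chloride traps on oxygen (silyl ketene acetal formation).

Step 11
Reactants: 15 benzyl 4-(dec-2-ynoyloxy)-2-heptyl-6-methoxybenzoate; 20 (E)-1,3-dimethoxy-1-(trimethylsilyloxy)buta-1,3-diene
Product: 23 benzyl 2-heptyl-4-[(2-heptyl-6-hydroxy-4-methoxybenzoyl)oxy]-6-methoxybenzoate, via cyclohexadiene cycloadduct 21 (not isolated), via aryl trimethylsilyl ether 22 (not isolated)
Conditions: 20 (2.5 equiv), PhMe, sealed tube, 120 °C; then 1 M HCl, THF, rt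
Reagents that add atoms: none
Why: This is a Diels–Alder reaction of normal electron demand in which the electron-rich diene adds to the aryl ynoate in a concerted but asynchronous [4+2] process, the CH2 terminus of 20 bonding to the heptyl-bearing beta carbon (C2–C3 of ring B) ahead of the ketene acetal carbon bonding to the alpha carbon (C1–C6). The closest known reaction type is the thermal cycloaddition of 1-alkoxy-1,3-dioxygenated butadienes to 3-alkyl alk-2-ynoates with aromatisation to resorcylates. Ring B, the only ring formed, closes by the intermolecular suprafacial union of the four diene carbons with the two alkyne carbons (in the stepwise limit a 6-exo-trig attack of the allenoate alpha carbon on the silyloxycarbenium carbon); cyclohexadiene 21 then loses methanol from its mixed ketal to give silyl ether 22, which is hydrolysed on acidic work-up. No stereocentre survives, since the ketal carbon of 21 forms as a racemate and becomes the planar C6. The step needs regioselectivity, which the matched polarisation of the partners secures (nucleophilic CH2 terminus of the diene, electrophilic beta carbon of the ynoate), and chemoselectivity for the triple bond, which the absence of a Lewis acid, the activating aryl ester and the shielded 2,6-disubstituted benzyl ester secure. Any 6-methoxy arene formed by the alternative loss of trimethylsilanol is compound 24 and converges in step 12.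

Step 12
Reactants: 23 benzyl 2-heptyl-4-[(2-heptyl-6-hydroxy-4-methoxybenzoyl)oxy]-6-methoxybenzoate
Product: 24 benzyl 4-[(2-heptyl-4,6-dimethoxybenzoyl)oxy]-2-heptyl-6-methoxybenzoate
Conditions: MeI (5 equiv), K2CO3 (3 equiv), anhydrous acetone, reflux
Reagents that add atoms: iodomethane, CI
Why: Williamson methylation of the chelated 6-hydroxyl should proceed under weakly basic anhydrous conditions, and both esters are 2,6-disubstituted benzoates that resist attack by carbonate or phenoxide.

Step 13
Reactants: 24 benzyl 4-[(2-heptyl-4,6-dimethoxybenzoyl)oxy]-2-heptyl-6-methoxybenzoate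
Product: 25 4-[(2-heptyl-4,6-dimethoxybenzoyl)oxy]-2-heptyl-6-methoxybenzoic acid (CNP0300299.0)
Conditions: H2 (1 atm), 10% Pd/C, EtOAc, rt
Reagents that add atoms: none
Why: Catalytic hydrogenolysis of the benzylic C–O bond over palladium on carbon frees the carboxylic acid under neutral conditions that leave the aryl ester, the aryl methyl ethers and both arenes untouched.

Compound list
1 | methyl orsellinate (methyl 2,4-dihydroxy-6-methylbenzoate) | COC(=O)c1c(C)cc(O)cc1O | starting material
2 | methyl 2-hydroxy-4-(methoxymethoxy)-6-methylbenzoate | COCOc1cc(C)c(C(=O)OC)c(O)c1 | intermediate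
3 | methyl 2-methoxy-4-(methoxymethoxy)-6-methylbenzoate | COCOc1cc(C)c(C(=O)OC)c(OC)c1 | intermediate
4 | 1-iodohexane | CCCCCCI | starting material
5 | benzylic lithium species of 3 (methyl 2-(lithiomethyl)-6-methoxy-4-(methoxymethoxy)benzoate) | [Li]Cc1cc(OCOC)cc(OC)c1C(=O)OC | intermediate (not isolated)
6 | methyl 2-heptyl-6-methoxy-4-(methoxymethoxy)benzoate | CCCCCCCc1cc(OCOC)cc(OC)c1C(=O)OC | intermediate
7 | potassium 2-heptyl-6-methoxy-4-(methoxymethoxy)benzoate | CCCCCCCc1cc(OCOC)cc(OC)c1C(=O)[O-].[K+] | intermediate (not isolated)
8 | 2-heptyl-6-methoxy-4-(methoxymethoxy)benzoic acid | CCCCCCCc1cc(OCOC)cc(OC)c1C(=O)O | intermediate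
9 | benzyl 2-heptyl-6-methoxy-4-(methoxymethoxy)benzoate | CCCCCCCc1cc(OCOC)cc(OC)c1C(=O)OCc1ccccc1 | intermediate
10 | benzyl 2-heptyl-4-hydroxy-6-methoxybenzoate | CCCCCCCc1cc(O)cc(OC)c1C(=O)OCc1ccccc1 | intermediate
11 | 1-nonyne | CCCCCCCC#C | starting material
12 | lithium non-1-yn-1-ide | CCCCCCCC#C[Li] | intermediate (not isolated)
13 | lithium dec-2-ynoate | CCCCCCCC#CC(=O)[O-].[Li+] | intermediate (not isolated)
14 | dec-2-ynoic acid | CCCCCCCC#CC(=O)O | intermediate
15 | benzyl 4-(dec-2-ynoyloxy)-2-heptyl-6-methoxybenzoate | CCCCCCCC#CC(=O)Oc1cc(CCCCCCC)c(C(=O)OCc2ccccc2)c(OC)c1 | intermediate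
16 | methyl acetoacetate | CC(=O)CC(=O)OC | starting material
17 | methyl 3,3-dimethoxybutanoate | COC(=O)CC(C)(OC)OC | intermediate (not isolated)
18 | methyl (E)-3-methoxybut-2-enoate | CO/C(C)=C/C(=O)OC | intermediate
19 | lithium 1,3-dimethoxybuta-1,3-dien-1-olate | C=C(OC)/C=C(\OC)O[Li] | intermediate (not isolated)
20 | (E)-1,3-dimethoxy-1-(trimethylsilyloxy)buta-1,3-diene | C=C(OC)/C=C(\OC)O[Si](C)(C)C | intermediate
21 | benzyl 2-heptyl-4-{[2-heptyl-4,6-dimethoxy-6-(trimethylsilyloxy)cyclohexa-1,4-diene-1-carbonyl]oxy}-6-methoxybenzoate (racemic at the ketal carbon) | CCCCCCCC1=C(C(=O)Oc2cc(CCCCCCC)c(C(=O)OCc3ccccc3)c(OC)c2)C(OC)(O[Si](C)(C)C)C=C(OC)C1 | intermediate (not isolated)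
22 | benzyl 2-heptyl-4-{[2-heptyl-4-methoxy-6-(trimethylsilyloxy)benzoyl]oxy}-6-methoxybenzoate | CCCCCCCc1cc(OC)cc(O[Si](C)(C)C)c1C(=O)Oc1cc(CCCCCCC)c(C(=O)OCc2ccccc2)c(OC)c1 | intermediate (not isolated)
23 | benzyl 2-heptyl-4-[(2-heptyl-6-hydroxy-4-methoxybenzoyl)oxy]-6-methoxybenzoate | CCCCCCCc1cc(OC(=O)c2c(CCCCCCC)cc(OC)cc2O)cc(OC)c1C(=O)OCc1ccccc1 | intermediate
24 | benzyl 4-[(2-heptyl-4,6-dimethoxybenzoyl)oxy]-2-heptyl-6-methoxybenzoate | CCCCCCCc1cc(OC(=O)c2c(CCCCCCC)cc(OC)cc2OC)cc(OC)c1C(=O)OCc1ccccc1 | intermediate
25 | 4-[(2-heptyl-4,6-dimethoxybenzoyl)oxy]-2-heptyl-6-methoxybenzoic acid (CNP0300299.0, no stereocentres) | CCCCCCCc1cc(OC(=O)c2c(CCCCCCC)cc(OC)cc2OC)cc(OC)c1C(=O)O | target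

Total step count: 13 steps.
Longest linear sequence: 10 steps (steps 1, 2, 3, 4, 5, 6, 8, 11, 12, 13).

Steps most likely to fail

Step 11. The cycloaddition to the beta-alkyl ynoate may be too slow, so that the diene is consumed by thermal decomposition, by adventitious hydrolysis or by attack on the aryl ester before ring B forms. The fallback gives up the benzannulation and forms the depside bond by acylation with a finished ring B acid.
- It sets out from 1, where exhaustive methylation (MeI, K2CO3, DMF) should give methyl 2,4-dimethoxy-6-methylbenzoate F1.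
- Lateral lithiation with LiN(iPr)2 in THF at −78 °C to the benzylic lithium species of this ester F2, then alkylation with 4, should give methyl 2-heptyl-4,6-dimethoxybenzoate F3.
- Saponification (KOH, DMSO–H2O, 90 °C) through potassium 2-heptyl-4,6-dimethoxybenzoate F4 and acidification should give 2-heptyl-4,6-dimethoxybenzoic acid F5.
- Activation with (CF3CO)2O in toluene at rt should give the mixed anhydride 2-heptyl-4,6-dimethoxybenzoic trifluoroacetic anhydride F6, which ionises readily to the acylium ion because of its two ortho substituents.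
- Addition of phenol 10 should then give 24 directly, where the fallback comes back to the route before step 13.

Step 3. The benzylic anion may condense with the ester group of unreacted 3, or alkylation may stop short or go twice. The fallback reverses the order of alkylation and saponification, so that the C–C bond is made on a carboxylate dianion that carries no electrophilic ester.
- It sets out from 3, where KOH in DMSO–H2O should give potassium 2-methoxy-4-(methoxymethoxy)-6-methylbenzoate F7 and, after cold acidification, 2-methoxy-4-(methoxymethoxy)-6-methylbenzoic acid F8.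
- Two equivalents of LiN(iPr)2 (or s-BuLi) in THF at −78 °C should give lithium 2-(lithiomethyl)-6-methoxy-4-(methoxymethoxy)benzoate F9.
- Alkylation with 4 should give lithium 2-heptyl-6-methoxy-4-(methoxymethoxy)benzoate F10, and cold acidification should give acid 8, where the route is rejoined at step 5.

Step 8. The nucleophilic catalyst or the phenol may add in conjugate fashion to the activated triple bond, and the O-acylisourea may rearrange by O-to-N acyl shift before the moderately nucleophilic phenol is acylated. The fallback replaces in-flask carbodiimide activation under nucleophilic catalysis by a preformed acylating agent and a non-nucleophilic base.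
- It sets out from 14, where oxalyl chloride with catalytic DMF in CH2Cl2 at 0 °C should give dec-2-ynoyl chloride F11.
- Addition of F11 to phenol 10 and 2,6-lutidine in CH2Cl2 at −20 °C should give 15, where the route is rejoined before step 11.

Further compounds
F1 | step 11 | methyl 2,4-dimethoxy-6-methylbenzoate | COC(=O)c1c(C)cc(OC)cc1OC
F2 | step 11 | methyl 2-(lithiomethyl)-4,6-dimethoxybenzoate | [Li]Cc1cc(OC)cc(OC)c1C(=O)OC
F3 | step 11 | methyl 2-heptyl-4,6-dimethoxybenzoate | CCCCCCCc1cc(OC)cc(OC)c1C(=O)OC
F4 | step 11 | potassium 2-heptyl-4,6-dimethoxybenzoate | CCCCCCCc1cc(OC)cc(OC)c1C(=O)[O-].[K+]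
F5 | step 11 | 2-heptyl-4,6-dimethoxybenzoic acid | CCCCCCCc1cc(OC)cc(OC)c1C(=O)O
F6 | step 11 | 2-heptyl-4,6-dimethoxybenzoic trifluoroacetic anhydride | CCCCCCCc1cc(OC)cc(OC)c1C(=O)OC(=O)C(F)(F)F
F7 | step 3 | potassium 2-methoxy-4-(methoxymethoxy)-6-methylbenzoate | COCOc1cc(C)c(C(=O)[O-])c(OC)c1.[K+]
F8 | step 3 | 2-methoxy-4-(methoxymethoxy)-6-methylbenzoic acid | COCOc1cc(C)c(C(=O)O)c(OC)c1
F9 | step 3 | lithium 2-(lithiomethyl)-6-methoxy-4-(methoxymethoxy)benzoate | [Li]Cc1cc(OCOC)cc(OC)c1C(=O)O[Li]
F10 | step 3 | lithium 2-heptyl-6-methoxy-4-(methoxymethoxy)benzoate | CCCCCCCc1cc(OCOC)cc(OC)c1C(=O)[O-].[Li+]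
F11 | step 8 | dec-2-ynoyl chloride | CCCCCCCC#CC(Cl)=O
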